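Everything rests on disconnecting C3–C4 of the gem-dimethylcyclohexane ring A (C1–C5, C10; abietane-type locants) of the taiwaniaquinoid half, so that this ring is closed last. A seco-A hydroxyquinone bearing trans arms on cyclopentane ring B (allyl at C10, CMe2–CO2N(phth) at C5) is first united with 4-epi-trans-communic acid in a perezone-type [5+2] cycloaddition. The key step then converts the redox-active ester into the tertiary C4 radical, which closes ring A 6-endo onto the allyl terminus in one operation. It exploits the quaternary gem-dimethyl C4 and the trans C5–C10 junction of rings A/B, which makes the competing 5-exo closure a strained trans-bicyclo[3.3.0]octane.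

Key step: step 12

Remarks
- Assumption: 4-epi-trans-communic acid (20, labda-8(17),12E,14-trien-18-oic acid) is taken as a commercial natural-product-grade starting material.
- Locants: taiwaniaquinoid half, ring A = C1–C5, C10 (C4 carries the two methyls); ring B = C5, C6, C8, C9, C10 (C7 = formyl carbon on C6); ring C = C8, C9, C11–C14. Labdane atoms carry primes (diene C12′=C13′–C14′=C15′). β is the face of ring B that bears the C10 methyl group, α the opposite face.
- Order of ring formation: ring B comes with 1, ring C is formed in step 8, the bicyclo[3.2.1]octene in step 11, ring A in step 12; the decalin comes with 20.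

Step 1
Reactants: 1 2-methylcyclopent-2-en-1-one; 2 methyl trimethylsilyl dimethylketene acetal; 3 allyl methyl carbonate
Product: 5 methyl 2-methyl-2-[(1R,2S)-2-methyl-3-oxo-2-(prop-2-en-1-yl)cyclopentyl]propanoate, via silyl enol ether 4 (not isolated)
Conditions: chiral B-(o-tolyl)oxazaborolidinium triflimide (20 mol %, antipode chosen for the 1R adduct), Ph3PO (25 mol %), toluene, −20 °C; then 3, Pd2(dba)3 (2.5 mol %), dppe (6 mol %), THF, 65 °C
Reagents that add atoms: 2, COC(O[Si](C)(C)C)=C(C)C; 3, C=CCOC(=O)OC
Why: A catalytic enantioselective Mukaiyama–Michael addition should set C5 by catalyst control and give the regiodefined C9–C10 silyl enol ether, whose Pd-catalysed allylation (Tsuji–Trost type) then creates the quaternary C10 with the allyl group entering anti to the bulky C5 tert-alkyl arm, so that allyl (α) and arm (β) are trans and the methyl is cis to the arm.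

Step 2
Reactants: 5 methyl 2-methyl-2-[(1R,2S)-2-methyl-3-oxo-2-(prop-2-en-1-yl)cyclopentyl]propanoate
Product: 6 methyl 2-methyl-2-[(1R,5S)-5-methyl-4-oxo-5-(prop-2-en-1-yl)cyclopent-2-en-1-yl]propanoate
Conditions: IBX (2 equiv), DMSO/toluene, 70 °C
Reagents that add atoms: none
Why: IBX-mediated α,β-dehydrogenation of a ketone can only run toward C8–C6 because C10 is quaternary, and no stereocentre is touched.

Step 3
Reactants: 6 methyl 2-methyl-2-[(1R,5S)-5-methyl-4-oxo-5-(prop-2-en-1-yl)cyclopent-2-en-1-yl]propanoate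
Product: 7 methyl 2-[(1R,2S,5S)-5-(1,3-dioxolan-2-yl)-2-methyl-3-oxo-2-(prop-2-en-1-yl)cyclopentyl]-2-methylpropanoate
Conditions: (n-Bu4N)4W10O32 (2 mol %), 1,3-dioxolane/MeCN, 390 nm LEDs, rt
Reagents that add atoms: 1,3-dioxolane, C1COCO1
Why: Decatungstate-photocatalysed hydrogen abstraction from C2–H of dioxolane followed by Giese addition of the nucleophilic dioxolanyl radical to the enone β-carbon C6, anti to the adjacent C5 arm, should install the masked C7 aldehyde on the α face (trans to the arm, which is also the thermodynamic arrangement of the later epimerisable aldehyde).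

Step 4
Reactants: 7 methyl 2-[(1R,2S,5S)-5-(1,3-dioxolan-2-yl)-2-methyl-3-oxo-2-(prop-2-en-1-yl)cyclopentyl]-2-methylpropanoate
Product: 8 2-[(1R,2S,5S)-5-(1,3-dioxolan-2-yl)-2-methyl-3-oxo-2-(prop-2-en-1-yl)cyclopentyl]-2-methylpropanoic acid
Conditions: KOH (5 equiv), MeOH/H2O, 70 °C; then 1 M HCl, 0 °C, to pH 4
Reagents that add atoms: potassium hydroxide, [K+].[OH-]
Why: Saponification of the hindered methyl ester is safe here because the acetal is base-stable, C10 is quaternary and neither C5 nor C6 is α to the ketone, so no epimerisation or retro-Michael path exists.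

Step 5
Reactants: 8 2-[(1R,2S,5S)-5-(1,3-dioxolan-2-yl)-2-methyl-3-oxo-2-(prop-2-en-1-yl)cyclopentyl]-2-methylpropanoic acid; 9 2,4,6-triisopropylbenzenesulfonohydrazide
Product: 10 2,4,6-triisopropylbenzenesulfonylhydrazone of 8 (C=N at C9)
Conditions: THF, 4 Å MS, rt
Reagents that add atoms: 9, CC(C)c1cc(C(C)C)c(S(=O)(=O)NN)c(C(C)C)c1
Why: Hydrazone condensation, catalysed by the substrate's own carboxylic acid so that the acetal is not exposed to mineral acid, provides the precursor for a Shapiro reaction.

Step 6
Reactants: 11 diisopropyl squarate (3,4-diisopropoxycyclobut-3-ene-1,2-dione)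
Product: 13 3-isopropoxy-4-isopropylcyclobut-3-ene-1,2-dione, via chloromagnesium alkoxide adduct 12 (not isolated)
Conditions: i-PrMgCl (1.05 equiv), THF, −78 °C; then 6 M HCl, CH2Cl2, rt
Reagents that add atoms: isopropylmagnesium chloride, CC(C)[Mg]Cl
Why: 1,2-Addition of the Grignard reagent to one squarate carbonyl and acid-mediated loss of isopropanol from the adduct is the standard route to 3-alkoxy-4-alkylcyclobutenediones.

Step 7
Reactants: 10 2,4,6-triisopropylbenzenesulfonylhydrazone of 8; 13 3-isopropoxy-4-isopropylcyclobut-3-ene-1,2-dione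
Product: 15 4-hydroxycyclobutenone adduct (ring B as C8=C9 cyclopentene bearing at C9 the 1-hydroxy-2-isopropoxy-3-isopropyl-4-oxocyclobut-2-en-1-yl group; carbinol centre as a mixture), via vinyllithium 14 (not isolated)
Conditions: n-BuLi (3.3 equiv), THF, −78 → 0 °C; then 13, −78 °C; aq. NH4Cl
Reagents that add atoms: 13, CC(C)OC1=C(C(C)C)C(=O)C1=O
Why: The Shapiro reaction should give the C9 vinyllithium regiospecifically (only C8 carries α-hydrogens, the carboxylate is inert), and this adds to the more electrophilic carbonyl of 13 (the one next to C–OiPr); the new carbinol centre is destroyed in step 8.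

Step 8
Reactants: 15 4-hydroxycyclobutenone adduct
Product: 17 2-[(1R,2R,3S)-1-(1,3-dioxolan-2-yl)-5-isopropoxy-6-isopropyl-3-methyl-4,7-dioxo-3-(prop-2-en-1-yl)-2,3,4,7-tetrahydro-1H-inden-2-yl]-2-methylpropanoic acid, via hydroquinone 16 (not isolated)
Conditions: toluene (degassed), 110 °C; then Ag2O (1.5 equiv), MgSO4, rt
Reagents that add atoms: none
Why: The Moore rearrangement (4π ring opening to a dienylketene, 6π electrocyclisation onto C8, tautomerisation) builds the fully substituted ring C with the pattern fixed by the cyclobutenone (OH at C11 and C14, OiPr at C12, iPr at C13), and Ag2O oxidises the hydroquinone to the p-quinone.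

Step 9
Reactants: 17 isopropoxyquinone acid
Product: 18 1,3-dioxoisoindolin-2-yl ester of 17 (N-acyloxyphthalimide)
Conditions: N-hydroxyphthalimide (1.2 equiv), DIC (1.3 equiv), DMAP (10 mol %), CH2Cl2, 0 °C → rt
Reagents that add atoms: N-hydroxyphthalimide, O=C1c2ccccc2C(=O)N1O
Why: Carbodiimide esterification gives the redox-active ester at a stage where the carboxylic acid is the only acylatable group, the quinone OH and the aldehyde still being masked.

Step 10
Reactants: 18 N-acyloxyphthalimide of 17
Product: 19 1,3-dioxoisoindolin-2-yl 2-[(1R,2R,3S)-1-formyl-5-hydroxy-6-isopropyl-3-methyl-4,7-dioxo-3-(prop-2-en-1-yl)-2,3,4,7-tetrahydro-1H-inden-2-yl]-2-methylpropanoate (seco-A hydroxyquinone)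
Conditions: 3 M aq. HCl/THF (1:3), 50 °C
Reagents that add atoms: water, O
Why: Aqueous acid should hydrolyse the dioxolane to the C7 aldehyde and the vinylogous isopropyl ester (addition–elimination at C12) to the 12-hydroxy-p-quinone, while the hindered N-acyloxyphthalimide resists acid hydrolysis and C6 keeps the thermodynamic α-formyl (trans to the C5 arm) configuration.

Step 11
Reactants: 19 seco-A hydroxyquinone; 20 4-epi-trans-communic acid
Product: 21 seco-A [5+2] adduct (target skeleton lacking the C3–C4 bond: bicyclo[3.2.1]octenedione with C14 as one-carbon bridge, ring B carrying 10α-allyl, 10β-methyl, 5β-CMe2CO2N(phth) and 6α-CHO, labdane unit as in the target)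
Conditions: BF3·OEt2 (0.5 equiv), CH2Cl2, −78 → −40 °C; pH 4 buffer work-up
Reagents that add atoms: 20, C=C1CC[C@@H]2[C@](C)(CCC[C@@]2(C)C(=O)O)[C@H]1C/C=C(\C)C=C
Why: In this perezone-type cationic [5+2] cycloaddition, Lewis-acid activation of the C11=O/C12–OH unit gives the C8–C9–C11–C12–C13 hydroxypentadienyl cation, which should add the terminal C14′=C15′ vinyl group with C15′ bonding to the less congested C13 and the resulting allyl cation closing at C14′ onto C8 from the α face (anti to the pseudo-axial C10 methyl and the C5 arm) with the side chain endo to the new enone bridge, setting C8, C13 and C14′ and leaving the C12 ketone/C11 enol.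

Step 12
Reactants: 21 seco-A [5+2] adduct
Product: 22 CNP0269191.1 (target)
Conditions: Ru(bpy)3(PF6)2 (2 mol %), Hantzsch ester (1.5 equiv), CH2Cl2 (0.005 M), 450 nm LEDs, rt
Reagents that add atoms: none
Why: Single-electron reduction of the N-acyloxyphthalimide by photogenerated Ru(I) fragments it into phthalimide anion, CO2 and the tertiary C4 radical, which adds to the terminal carbon (C3) of the C10 allyl arm; the secondary C2 radical is then quenched by hydrogen transfer from the Hantzsch ester. The closest known reaction type is the reductive decarboxylative radical cyclisation of redox-active esters under photoredox conditions. Ring A is closed in the 6-endo-trig mode through a chair-like transition state that is already trans-fused to ring B. No new stereocentre is formed, since C4 carries two methyl groups and C2 and C3 become CH2, while the trans C5/C10 junction was fixed in step 1. The selectivity needed is 6-endo over 5-exo and over premature reduction: the trans arms on ring B make the 5-exo product a strained trans-bicyclo[3.3.0]octane, and high dilution with a slow hydrogen donor favours cyclisation of the long-lived tertiary radical. The isolated labdane alkenes, the aldehyde and the diosphenol should not be reduced at the Ru(I) potential and are poor acceptors for a nucleophilic tertiary radical.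

Compound list
1 | 2-methylcyclopent-2-en-1-one | CC1=CCCC1=O | starting material
2 | methyl trimethylsilyl dimethylketene acetal, [(1-methoxy-2-methylprop-1-en-1-yl)oxy]trimethylsilane | COC(O[Si](C)(C)C)=C(C)C | starting material
3 | allyl methyl carbonate | C=CCOC(=O)OC | starting material
4 | methyl 2-methyl-2-[(1R)-2-methyl-3-(trimethylsilyloxy)cyclopent-2-en-1-yl]propanoate | COC(=O)C(C)(C)[C@@H]1CCC(O[Si](C)(C)C)=C1C | intermediate
5 | methyl 2-methyl-2-[(1R,2S)-2-methyl-3-oxo-2-(prop-2-en-1-yl)cyclopentyl]propanoate (allyl trans to the ester arm) | O=C1CC[C@@H](C(C)(C)C(=O)OC)[C@]1(C)CC=C | intermediate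
6 | methyl 2-methyl-2-[(1R,5S)-5-methyl-4-oxo-5-(prop-2-en-1-yl)cyclopent-2-en-1-yl]propanoate | O=C1C=C[C@@H](C(C)(C)C(=O)OC)[C@]1(C)CC=C | intermediate
7 | methyl 2-[(1R,2S,5S)-5-(1,3-dioxolan-2-yl)-2-methyl-3-oxo-2-(prop-2-en-1-yl)cyclopentyl]-2-methylpropanoate | O=C1C[C@H](C2OCCO2)[C@@H](C(C)(C)C(=O)OC)[C@]1(C)CC=C | intermediate
8 | 2-[(1R,2S,5S)-5-(1,3-dioxolan-2-yl)-2-methyl-3-oxo-2-(prop-2-en-1-yl)cyclopentyl]-2-methylpropanoic acid | O=C1C[C@H](C2OCCO2)[C@@H](C(C)(C)C(=O)O)[C@]1(C)CC=C | intermediate
9 | 2,4,6-triisopropylbenzenesulfonohydrazide | CC(C)c1cc(C(C)C)c(S(=O)(=O)NN)c(C(C)C)c1 | starting material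
10 | 2,4,6-triisopropylbenzenesulfonylhydrazone of 8 | CC(C)c1cc(C(C)C)c(S(=O)(=O)NN=C2C[C@H](C3OCCO3)[C@@H](C(C)(C)C(=O)O)[C@]2(C)CC=C)c(C(C)C)c1 | intermediate
11 | diisopropyl squarate | CC(C)OC1=C(OC(C)C)C(=O)C1=O | starting material
12 | chloromagnesium alkoxide of 4-hydroxy-2,3-diisopropoxy-4-isopropylcyclobut-2-en-1-one | CC(C)OC1=C(OC(C)C)C(O[Mg]Cl)(C(C)C)C1=O | intermediate
13 | 3-isopropoxy-4-isopropylcyclobut-3-ene-1,2-dione | CC(C)OC1=C(C(C)C)C(=O)C1=O | intermediate
14 | C9 vinyllithium (lithium carboxylate) from 10 | [Li]C1=C[C@H](C2OCCO2)[C@@H](C(C)(C)C(=O)O[Li])[C@]1(C)CC=C | intermediate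
15 | 4-hydroxycyclobutenone adduct (carbinol centre as a mixture) | O1CCOC1[C@@H]2[C@@H](C(C)(C)C(=O)O)[C@](C)(CC=C)C(=C2)C3(O)C(OC(C)C)=C(C(C)C)C3=O | intermediate
16 | 2-[(1R,2R,3S)-1-(1,3-dioxolan-2-yl)-4,7-dihydroxy-5-isopropoxy-6-isopropyl-3-methyl-3-(prop-2-en-1-yl)-2,3-dihydro-1H-inden-2-yl]-2-methylpropanoic acid | O1CCOC1[C@@H]2[C@@H](C(C)(C)C(=O)O)[C@](C)(CC=C)c3c2c(O)c(C(C)C)c(OC(C)C)c3O | intermediate
17 | 2-[(1R,2R,3S)-1-(1,3-dioxolan-2-yl)-5-isopropoxy-6-isopropyl-3-methyl-4,7-dioxo-3-(prop-2-en-1-yl)-2,3,4,7-tetrahydro-1H-inden-2-yl]-2-methylpropanoic acid | O1CCOC1[C@@H]2[C@@H](C(C)(C)C(=O)O)[C@](C)(CC=C)C3=C2C(=O)C(C(C)C)=C(OC(C)C)C3=O | intermediate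
18 | 1,3-dioxoisoindolin-2-yl ester of 17 | O1CCOC1[C@@H]2[C@@H](C(C)(C)C(=O)ON4C(=O)c5ccccc5C4=O)[C@](C)(CC=C)C3=C2C(=O)C(C(C)C)=C(OC(C)C)C3=O | intermediate
19 | 1,3-dioxoisoindolin-2-yl 2-[(1R,2R,3S)-1-formyl-5-hydroxy-6-isopropyl-3-methyl-4,7-dioxo-3-(prop-2-en-1-yl)-2,3,4,7-tetrahydro-1H-inden-2-yl]-2-methylpropanoate | O=C[C@@H]1[C@@H](C(C)(C)C(=O)ON3C(=O)c4ccccc4C3=O)[C@](C)(CC=C)C2=C1C(=O)C(C(C)C)=C(O)C2=O | intermediate
20 | 4-epi-trans-communic acid, (1R,4aR,5S,8aR)-1,4a-dimethyl-6-methylidene-5-[(2E)-3-methylpenta-2,4-dien-1-yl]decahydronaphthalene-1-carboxylic acid | C=C1CC[C@@H]2[C@](C)(CCC[C@@]2(C)C(=O)O)[C@H]1C/C=C(\C)C=C | starting material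
21 | seco-A [5+2] adduct (10α-allyl, 10β-methyl, 5β-CMe2CO2N(phth), 6α-CHO) | C=C1CC[C@@H]2[C@](C)(CCC[C@@]2(C)C(=O)O)[C@H]1C/C=C(\C)[C@H]1C[C@@]2(C(C)C)C(=O)C(O)=C3[C@@]1(C2=O)[C@H](C=O)[C@@H](C(C)(C)C(=O)ON4C(=O)c5ccccc5C4=O)[C@]3(C)CC=C | intermediate
22 | CNP0269191.1 | C=C1CC[C@@H]2[C@](C)(CCC[C@@]2(C)C(=O)O)[C@H]1C/C=C(\C)[C@H]1C[C@@]2(C(C)C)C(=O)C(O)=C3[C@@]1(C2=O)[C@H](C=O)[C@H]1C(C)(C)CCC[C@]31C | target

Total step count: 12. Longest linear sequence: 11 steps (steps 1–5 and 7–12, from 1); step 6 prepares reagent 13.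

Steps most likely to fail

Step 11. The cycloaddition may leak into [4+2] addition of the whole diene, attack by the exocyclic methylene, or Lewis-acid chemistry at the free aldehyde. Facial control may also be eroded because ring A, which shields the β face in the natural series, is still open. The fallback sets out from 18 and comes back at 21. Mild acetal hydrolysis (PPTS, wet acetone, 50 °C), which leaves the vinylogous isopropyl ester intact, would give the 12-isopropoxyquinone aldehyde F1. F1 and 20 would then be combined under bidentate titanium(IV) activation (TiCl4/Ti(OiPr)4, CH2Cl2, −78 °C), the established mode for cationic [5+2] cycloadditions of 2-alkoxy-1,4-benzoquinones with alkenes, with the metal held between O11 and O12. The isopropyl oxocarbenium ion formed on ring closure should lose its isopropyl group to chloride and give 21 directly.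

Step 12. Hydrogen transfer to the tertiary C4 radical may outrun ring closure and give the open-chain isopropyl compound, or the photoreductant may attack the diosphenol. The fallback sets out from 21 and comes back at 22. Visible-light decarboxylative iodination conditions without any hydrogen donor (LiI, PPh3, 456 nm, MeCN) would let the radical cyclise and be captured by iodine, giving the ring-closed C2 iodide F2 in an atom-transfer radical cyclisation. F2 would then be reduced at normal concentration with Bu3SnH/AIBN (toluene, 80 °C) to 22.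

Step 1. Enantio-induction in the Mukaiyama–Michael addition to an α-substituted cyclopentenone may be insufficient, and O- or α′-allylation may erode the trapping. The fallback sets out from 1, 2 and 3 and comes back at 5. The addition would be run with an achiral Lewis acid (TMSOTf cat., CH2Cl2, −78 °C) and followed by the same Pd-catalysed allylation, whose trans selectivity is substrate-controlled. This gives 4 together with the enantiomeric silyl enol ether F3, and hence 5 together with the enantiomeric keto ester F4. Preparative chiral SFC of the racemate would then supply 5.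

Further compounds
F1 | step 11 | 1,3-dioxoisoindolin-2-yl 2-[(1R,2R,3S)-1-formyl-5-isopropoxy-6-isopropyl-3-methyl-4,7-dioxo-3-(prop-2-en-1-yl)-2,3,4,7-tetrahydro-1H-inden-2-yl]-2-methylpropanoate | O=C[C@@H]1[C@@H](C(C)(C)C(=O)ON3C(=O)c4ccccc4C3=O)[C@](C)(CC=C)C2=C1C(=O)C(C(C)C)=C(OC(C)C)C2=O
F2 | step 12 | 2-iodo derivative of 22 (iodine on C2 of ring A, configuration at C2 open) | C=C1CC[C@@H]2[C@](C)(CCC[C@@]2(C)C(=O)O)[C@H]1C/C=C(\C)[C@H]1C[C@@]2(C(C)C)C(=O)C(O)=C3[C@@]1(C2=O)[C@H](C=O)[C@H]1C(C)(C)CC(I)C[C@]31C
F3 | step 1 | methyl 2-methyl-2-[(1S)-2-methyl-3-(trimethylsilyloxy)cyclopent-2-en-1-yl]propanoate (enantiomer of 4) | COC(=O)C(C)(C)[C@H]1CCC(O[Si](C)(C)C)=C1C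
F4 | step 1 | methyl 2-methyl-2-[(1S,2R)-2-methyl-3-oxo-2-(prop-2-en-1-yl)cyclopentyl]propanoate (enantiomer of 5) | O=C1CC[C@H](C(C)(C)C(=O)OC)[C@@]1(C)CC=C
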